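## Structural features

The target is an aryl alkyl ether between two bicyclic halves: O7 of 6,8-dimethoxycoumarin (a benzene ring fused to an α-pyrone) is bonded to C11, the CH2 group on C9 of a trans-fused decalin sesquiterpene (rings A and B; drimane numbering C1–C15 is used throughout, and β means the face of the C10 methyl group). Ring A carries the acetoxy group at C3 beside the gem-dimethyl carbon C4, and ring B carries the trisubstituted C7=C8 olefin with the C8 methyl group. The four stereocentres cluster around the two quaternary carbons: C5 (α-H) and C10 (β-CH3) are neighbours at the ring fusion, C9 is bonded to C10, and C3 (β-OAc, equatorial) is separated from C5 only by C4. At C9 the CH2OAr group is on the α face, axial and anti to the angular methyl group; this is the less stable 9-epi arrangement and cannot be reached by equilibration or by addition to the less hindered face of an exocyclic olefin. The sensitive groups are the coumarin lactone (hydroxide, hydride, organometallic reagents), the acetate, the C7=C8 olefin (acid moves it to C8=C9) and the allylic C9–H next to the aryloxymethyl group (base-induced loss of the phenoxide). The real difficulty is the absolute configuration of the quaternary C10 in a ring system crowded by the C4 methyl groups, together with the axial C9–C11 bond beside it. The key step uses the fact that C5–C10 of ring B, with methyl groups on C8 and C10, the C7=C8 olefin and oxygen-bearing positions C6 and C9, has the carbon pattern of 2,6-dimethyl-1,4-benzoquinone, while C1–C4 with the C3 oxygen and the C4 gem-dimethyl group has that of a 3-silyloxy-4-methylpenta-1,3-diene, so ring A can be closed across C5–C10 by forming C1–C10 and C4–C5.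

## Logic of the disconnections

21 ⇒ 20. The O3–acetyl bond is cut first. The ester would not survive the hydrazine, hydride and organolithium steps that build the terpene, so it goes on last and earlier intermediates carry a silyl ether at O3. The forward acylation only has to distinguish a secondary hydroxyl from a lactone.

20 ⇒ 19. The O3–Si bond is restored. The silyl ether is a spectator that has to last from 8 to 19. Its removal must use a fluoride source acidic enough to leave the lactone closed.

19 ⇒ 17 + 18. The C11–O(aryl) bond is cut, dividing the molecule into the complete, purchasable aromatic half 18 and the terpene alcohol 17. This is the most convergent cut available. The forward step must couple a β-branched, axial primary alcohol with a phenol flanked by two methoxy groups, without base strong enough to open the lactone or to eliminate across C9–C11.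

17 ⇒ 15 ⇒ 14. The C9–C11 bond is cut, and C11 is traced back to a CH2 group on O7 (the O7–CH2 bond of 15). Removing C11 turns the axial substituent into an allylic alcohol, 14, and the configuration of C9 into that of C7, because a [2,3] shift delivers carbon to the face from which oxygen leaves. The demand is a 7α-oxygen next to a C8=C9 olefin and a carbanion on the ether carbon, hence the robust silyl ether at O3.

14 ⇒ 12 ⇒ 11. The allylic alcohol is transposed back to the enone: the C7–O bond of 14 becomes one bond of the epoxide in 12, and C8=C9 becomes the C9 carbonyl of 11. This puts the only oxygen of ring B on C9, where the quinone has it. The forward steps require α-face epoxidation and hydrazone formation at a hindered ketone.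

11 ⇒ 9 ⇒ 8 ⇒ 7 ⇒ 6. A second oxygen is added back at C6 (acetate in 9, hydroxyl in 8 and 7, carbonyl in 6) and the C3–H bond is cut to return the C3 ketone. Ring B becomes an enedione and ring A a ketone, the oxidation pattern of a quinone cycloadduct. The forward steps must tell three carbonyl groups apart (C9 lies between C10 and the methyl-bearing C8 and is left alone), reduce C3 from the α face, silylate O3 but not O6, and remove O6 reductively without touching C7=C8.

6 ⇒ 5 ⇒ 4. The C3 carbonyl is returned to its silyl enol ether and the C5–H bond is inverted, giving cis-fused 4, which is what a cycloaddition to a quinone produces directly. The demand is that C5, α to the C6 carbonyl, can be equilibrated to the trans ring fusion before C6 is reduced.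

4 ⇒ 2 + 3. The bonds C1–C10 and C4–C5 are cut, opening ring A and removing both ring-fusion stereocentres at once. Two achiral compounds remain. The forward cycloaddition must choose one of the two enantiotopic faces of a double bond of 3 and must pair the gem-dimethyl terminus of 2 with the unsubstituted olefinic carbon of 3.

2 ⇒ 1. The O–Si bond is cut. 1 has a single enolizable position, so silylation has no regiochemical problem; the only choice is a silyl group that survives step 2.

## Other disconnections considered

Alternative 1: The cut removes C4–C5 and C9–C10 together and unfolds rings A and B into epoxy polyene A1, the (2Z,6E)-10,11-epoxyfarnesyl ether of 18 with one (S)-configured epoxide. In the forward direction MeAlCl2 would open the epoxide at its tertiary carbon, the two trisubstituted olefins would add in turn through a chair–chair array, and loss of a C7 proton would give alcohol A2, which is the same structure as 20.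
- In its favour: all four stereocentres would follow from one catalytically introduced epoxide centre, the 2Z geometry translates directly into the axial C9 substituent, the coumarin is present from the start, and no protecting group is needed. A1 should be reachable in about five steps (O-alkylation of 18 with a Z-configured farnesyl electrophile, terminal asymmetric dihydroxylation, sulfonylation, ring closure), so the target would need about seven steps against fourteen here.
- Against it: the allylic aryloxy group deactivates the 2,3-olefin inductively and can ionize under the Lewis acid, so monocyclization and loss of the phenol compete. A Z olefin must pass through an array with an axial CH2OAr group. The lactone and methoxy groups bind the promoter. The final proton loss can occur toward C7, C9 or the C8 methyl group and is hard to steer.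
- Comparison: on convergence, atom economy and step count Alternative 1 is the better plan. On predictability the chosen plan is better, since it replaces one cascade with little external control by events that each have an identified control element.

Alternative 2: The cut goes through ring B at C5–C6 and C9–C10 and leads to triene A3, a (Z)-3-methylpenta-2,4-dienyl mesaconate whose second carboxyl group is bound as the N-acyl (R)-4-benzyloxazolidinone. In the forward direction Et2AlCl would chelate the imide and the tethered diene would add to the trisubstituted dienophile to give lactone A4, in which ring B, the C7=C8 olefin with its methyl group, C11 and the stereocentres C5, C9 and C10 are in place.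
- In its favour: the cis relation of C11 and C1 across C9–C10 (the 9-epi arrangement that costs the chosen plan steps 8 to 11) is enforced by the Z diene and the short tether, C11 is present from the outset, and the auxiliary is an independent handle on absolute configuration. On the C9 problem this plan is the better of the two.
- Against it: ester tethers resist the required s-cis arrangement and Z dienes with an inside substituent are reluctant. Ring A is still missing: C1 and C4 are both at the carboxylic acid oxidation level, and C2, C3, two methyl groups and the C3 stereocentre must be added and the ring closed next to quaternary C10 and a now epimerizable C5–H.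
- Comparison: that annulation would probably need more steps than the chosen plan spends after its cycloaddition, so overall step economy is judged equal at best. The chosen plan obtains the whole skeleton of both rings except C11 in one step from two simple components.

Alternative 3: Here the terpene is left intact and the arene is dismantled. The cut at C4a–C8a of the coumarin leads back to cyclobutenone A5, a 4-alkenyl-2,4-dimethoxycyclobutenone carrying the terpenyl ether on C3, to be assembled from a four-carbon squaric acid derivative, alcohol 17 and a three-carbon alkenyl nucleophile. In the forward direction heating to about 140 °C would open the four-membered ring to a dienyl ketene, six-electron closure and tautomerization would give phenol A6, and unmasking of the aldehyde, olefination and lactonization would complete the pyranone.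
- In its favour: the C11–O bond would be made by addition–elimination of the alkoxide of 17 to a vinylogous ester, which avoids coupling a doubly ortho-substituted phenol with a hindered primary alcohol (step 12). On that single bond it is the equal or the better of the chosen plan, and the arene substitution pattern is fixed by construction.
- Against it: it consumes the same alcohol 17 and so does nothing for the real difficulty. It replaces one step using a commercial phenol by about six linear steps on the most valuable intermediate. The two carbonyl groups of the squarate must be differentiated, and the C7=C8 olefin and the ether must endure prolonged heating.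
- Comparison: structurally the two plans are complementary rather than rival, and the pericyclic cascade is mechanistically dependable, but in step economy the chosen plan is clearly ahead.

Key step: step 2

Assumption: the catalyst derived from (R)-α,α-diphenylprolinol is taken to expose the face of 3 that leads to 4; if the sense of induction is the opposite, the enantiomeric catalyst is used and nothing else changes.

## Route

Step 1
Reactants: 1 4-methylpent-1-en-3-one
Product: 2 4-methyl-3-(triisopropylsilyloxy)penta-1,3-diene
Conditions: i-Pr3SiOSO2CF3 (1.1 equiv), Et3N (1.5 equiv), CH2Cl2, 0 → 23 °C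
Reagents that add atoms: triisopropylsilyl trifluoromethanesulfonate, CC(C)[Si](C(C)C)(C(C)C)OS(=O)(=O)C(F)(F)F
Why: Soft enolization: the silyl triflate activates the carbonyl and the amine removes the only enolizable proton (the isopropyl methine), which should give the cross-conjugated silyl dienol ether, a known way to 2-silyloxydienes from vinyl ketones. The triisopropylsilyl group is chosen over trimethylsilyl so that the enol ether withstands the strongly acidic catalyst of step 2 and chromatography.

Step 2
Reactants: 2 4-methyl-3-(triisopropylsilyloxy)penta-1,3-diene; 3 2,6-dimethyl-1,4-benzoquinone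
Product: 4 3-(triisopropylsilyloxy)-11-nor-5β-drima-2,7-diene-6,9-dione, the cis-fused adduct (5β-H, 10β-CH3), (4aR,8aS)-2,5,5,8a-tetramethyl-6-(triisopropylsilyloxy)-4a,5,8,8a-tetrahydronaphthalene-1,4-dione
Conditions: 3 (1.0 equiv), 2 (1.5 equiv), (R)-3,3-diphenyl-1-(o-tolyl)tetrahydro-1H,3H-pyrrolo[1,2-c][1,3,2]oxazaborole (C24H24BNO, 20 mol%) + HN(SO2CF3)2 (18 mol%), CH2Cl2, −78 → −40 °C
Reagents that add atoms: none
Why: The protonated oxazaborolidine acts as a chiral boron Lewis acid on a quinone carbonyl and the s-cis diene adds to one C=C bond of 3 in a concerted but asynchronous [4+2] cycloaddition; the closest known reaction type is the oxazaborolidinium-catalysed enantioselective Diels–Alder reaction of 1,4-benzoquinones with 2-silyloxy-1,3-dienes. Ring A is closed by this intermolecular suprafacial [4+2] event, in which C4–C5 forms in advance of C1–C10, so no separate cyclization mode has to be met. C10 is set by the catalyst, which screens one face of the bound enedione so that only one of the two double bonds of 3 is attacked from its open face; C5 follows from C10 because addition to the dienophile is suprafacial, which makes the ring fusion cis. Endo and exo approach lead to the same product because the diene termini (CH2 and C(CH3)2) carry no stereogenic substituents. The regiochemistry needed is C(CH3)2 to the unsubstituted quinone carbon and CH2 to the methyl-bearing one: the gem-dimethyl terminus is the nucleophilic α-carbon of the silyl enol ether, and the reverse pairing would have to join two fully substituted carbons. Mono-addition is secured because the remaining enedione double bond of 4 lies next to the new quaternary C10 and is a poorer dienophile than 3. The bulky silyloxy group on C3 of the diene favours the s-cis conformer and offsets the inside methyl group on C4, and the triisopropylsilyl enol ether should survive the acidic catalyst.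

Step 3
Reactants: 4 3-(triisopropylsilyloxy)-11-nor-5β-drima-2,7-diene-6,9-dione
Product: 6 11-nor-5α-drim-7-ene-3,6,9-trione, via trans-fused silyl enol ether 5 (not isolated)
Conditions: 1,8-diazabicyclo[5.4.0]undec-7-ene (0.1 equiv), THF, 23 °C; then 2 M HCl (aq), 23 °C
Reagents that add atoms: none
Why: Base-mediated epimerization through the C5–C6 dienolate is carried out while C3 is still masked, so no C2 enolate can add across the ring to the enedione; aqueous acid then hydrolyses the silyl enol ether. C5 is set under thermodynamic control, the trans isomer being expected to prevail because both ring A bonds are then equatorial on the flat enedione ring.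

Step 4
Reactants: 6 11-nor-5α-drim-7-ene-3,6,9-trione
Product: 7 3β,6β-dihydroxy-11-nor-5α-drim-7-en-9-one
Conditions: NaBH4 (1.0 equiv), CeCl3·7H2O (1.0 equiv), MeOH, −78 → −20 °C
Reagents that add atoms: none
Why: Luche-type 1,2-reduction should take the C3 and C6 carbonyls and leave the C9 carbonyl, which lies between quaternary C10 and the methyl-bearing C8. Hydride is delivered axially from the α face because the β face is screened by the 4β- and 10β-methyl groups, which sets the equatorial 3β-alcohol; the 6β-alcohol formed in the same way is removed later, so its configuration is of no consequence.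

Step 5
Reactants: 7 3β,6β-dihydroxy-11-nor-5α-drim-7-en-9-one
Product: 8 3β-(tert-butyldimethylsilyloxy)-6β-hydroxy-11-nor-5α-drim-7-en-9-one
Conditions: t-BuMe2SiCl (1.3 equiv), imidazole (3 equiv), DMF, 23 °C
Reagents that add atoms: tert-butyldimethylsilyl chloride, CC(C)(C)[Si](C)(C)Cl
Why: Silylation with the chloride–imidazole system is sensitive to hindrance: the equatorial 3β-hydroxyl should react, whereas the 6β-hydroxyl is syn-axial to both the 10β- and the 4β-methyl group and should not.

Step 6
Reactants: 8 3β-(tert-butyldimethylsilyloxy)-6β-hydroxy-11-nor-5α-drim-7-en-9-one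
Product: 9 6β-acetoxy-3β-(tert-butyldimethylsilyloxy)-11-nor-5α-drim-7-en-9-one
Conditions: Ac2O (5 equiv), 4-(dimethylamino)pyridine (1 equiv), pyridine, 60 °C
Reagents that add atoms: acetic anhydride, CC(=O)OC(C)=O
Why: Acyl transfer through the acylpyridinium ion turns the hydroxyl group γ to the enone carbonyl into a leaving group; heat and a full equivalent of the nucleophilic catalyst are used because the alcohol is strongly hindered.

Step 7
Reactants: 9 6β-acetoxy-3β-(tert-butyldimethylsilyloxy)-11-nor-5α-drim-7-en-9-one
Product: 11 3β-(tert-butyldimethylsilyloxy)-11-nor-5α-drim-7-en-9-one, via deconjugated 6-en-9-one 10 (not isolated)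
Conditions: SmI2 (2.5 equiv), MeOH (5 equiv), THF, −78 °C; then 1,8-diazabicyclo[5.4.0]undec-7-ene (1 equiv), −78 → 23 °C
Reagents that add atoms: none
Why: Two-electron reduction of the enone expels the γ-acetate and leaves a dienolate (the known reductive cleavage of γ-acyloxy enones); protonation at C8 or C6 gives 10 or 11, and the amidine base should move the olefin of 10 into conjugation. C5 is not involved and C7=C8 is regenerated.

Step 8
Reactants: 11 3β-(tert-butyldimethylsilyloxy)-11-nor-5α-drim-7-en-9-one
Product: 12 3β-(tert-butyldimethylsilyloxy)-7α,8α-epoxy-11-nor-5α-driman-9-one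
Conditions: 30% H2O2 (aq, 5 equiv), NaOH (aq, 0.5 equiv), MeOH, 0 → 23 °C
Reagents that add atoms: hydrogen peroxide, OO
Why: Weitz–Scheffer nucleophilic epoxidation: hydroperoxide should add axially to C7 from the α face, anti to the β-methyl groups on C10 and C4, and the enolate then closes onto oxygen. This sets C7 and C8 as the α-epoxide.

Step 9
Reactants: 12 3β-(tert-butyldimethylsilyloxy)-7α,8α-epoxy-11-nor-5α-driman-9-one
Product: 14 3β-(tert-butyldimethylsilyloxy)-11-nor-5α-drim-8-en-7α-ol, via epoxy hydrazone 13 (not isolated)
Conditions: N2H4·H2O (5 equiv), AcOH (0.5 equiv), MeOH, 0 → 23 °C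
Reagents that add atoms: none
Why: Wharton transposition: the hydrazone opens the epoxide at C8–O to an alkenyl diazene, which loses N2 to give the C8=C9 olefin. The C7–O bond is never broken, so the 7α configuration from step 8 is kept.

Step 10
Reactants: 14 3β-(tert-butyldimethylsilyloxy)-11-nor-5α-drim-8-en-7α-ol
Product: 15 3β-(tert-butyldimethylsilyloxy)-7α-[(tributylstannyl)methoxy]-11-nor-5α-drim-8-ene
Conditions: KH (1.5 equiv), Bu3SnCH2I (1.3 equiv), THF, 0 → 23 °C
Reagents that add atoms: (iodomethyl)tributylstannane, CCCC[Sn](CCCC)(CCCC)CI
Why: Williamson etherification of the potassium alkoxide with the primary iodide, the standard preparation of substrates for the Still–Wittig shift; the silyl ether and the olefin are inert.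

Step 11
Reactants: 15 3β-(tert-butyldimethylsilyloxy)-7α-[(tributylstannyl)methoxy]-11-nor-5α-drim-8-ene
Product: 17 3β-(tert-butyldimethylsilyloxy)-9βH-drim-7-en-11-ol (CH2OH on the α face of C9), via lithiomethyl ether 16 (not isolated)
Conditions: n-BuLi (2 equiv), THF, −78 → −20 °C; aq. NH4Cl
Reagents that add atoms: none
Why: Tin–lithium exchange gives the α-alkoxy carbanion, which undergoes the [2,3]-sigmatropic Still–Wittig shift. The shift is suprafacial, so carbon is delivered to C9 on the α face from which O7 leaves, anti to the C10 methyl group; this sets C9 with the axial CH2OH and creates C7=C8.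

Step 12
Reactants: 17 3β-(tert-butyldimethylsilyloxy)-9βH-drim-7-en-11-ol; 18 isofraxidin (7-hydroxy-6,8-dimethoxycoumarin)
Product: 19 7-{[3β-(tert-butyldimethylsilyloxy)-9βH-drim-7-en-11-yl]oxy}-6,8-dimethoxycoumarin
Conditions: 18 (1.5 equiv), PPh3 (2 equiv), diisopropyl azodicarboxylate (2 equiv), THF, 0 → 23 °C
Reagents that add atoms: none
Why: Mitsunobu etherification: the acidic phenol protonates the betaine and its anion displaces the alkoxyphosphonium group at primary C11, so no stereocentre is touched. The neutral conditions spare the lactone and avoid elimination across C9–C11.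

Step 13
Reactants: 19 7-{[3β-(tert-butyldimethylsilyloxy)-9βH-drim-7-en-11-yl]oxy}-6,8-dimethoxycoumarin
Product: 20 7-[(3β-hydroxy-9βH-drim-7-en-11-yl)oxy]-6,8-dimethoxycoumarin
Conditions: HF·pyridine, pyridine, THF, 0 → 23 °C
Reagents that add atoms: none
Why: Fluoride cleaves the Si–O bond under buffered, mildly acidic conditions, which should leave the lactone, the aryl ether and the trisubstituted olefin untouched.

Step 14
Reactants: 20 7-[(3β-hydroxy-9βH-drim-7-en-11-yl)oxy]-6,8-dimethoxycoumarin
Product: 21 7-[(3β-acetoxy-9βH-drim-7-en-11-yl)oxy]-6,8-dimethoxycoumarin, (2S,4aS,5R,8aR)-5-{[(6,8-dimethoxy-2-oxo-2H-chromen-7-yl)oxy]methyl}-1,1,4a,6-tetramethyl-1,2,3,4,4a,5,8,8a-octahydronaphthalen-2-yl acetate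
Conditions: Ac2O (3 equiv), pyridine, 4-(dimethylamino)pyridine (0.1 equiv), CH2Cl2, 23 °C
Reagents that add atoms: acetic anhydride, CC(=O)OC(C)=O
Why: Acylation of the equatorial 3β-hydroxyl with nucleophilic catalysis; no other nucleophilic group is present.

## Compound list

1 | 4-methylpent-1-en-3-one | C=CC(=O)C(C)C | starting material
2 | 4-methyl-3-(triisopropylsilyloxy)penta-1,3-diene | C=CC(O[Si](C(C)C)(C(C)C)C(C)C)=C(C)C | intermediate
3 | 2,6-dimethyl-1,4-benzoquinone | CC1=CC(=O)C=C(C)C1=O | starting material
4 | 3-(triisopropylsilyloxy)-11-nor-5β-drima-2,7-diene-6,9-dione (cis-fused adduct, 4aR,8aS) | O=C1C(C)=CC(=O)[C@@H]2C(C)(C)C(O[Si](C(C)C)(C(C)C)C(C)C)=CC[C@]12C | intermediate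
5 | 3-(triisopropylsilyloxy)-11-nor-5α-drima-2,7-diene-6,9-dione (trans-fused silyl enol ether) | O=C1C(C)=CC(=O)[C@H]2C(C)(C)C(O[Si](C(C)C)(C(C)C)C(C)C)=CC[C@]12C | intermediate (not isolated)
6 | 11-nor-5α-drim-7-ene-3,6,9-trione | O=C1C(C)=CC(=O)[C@H]2C(C)(C)C(=O)CC[C@]12C | intermediate
7 | 3β,6β-dihydroxy-11-nor-5α-drim-7-en-9-one | O=C1C(C)=C[C@@H](O)[C@H]2C(C)(C)[C@@H](O)CC[C@]12C | intermediate
8 | 3β-(tert-butyldimethylsilyloxy)-6β-hydroxy-11-nor-5α-drim-7-en-9-one | O=C1C(C)=C[C@@H](O)[C@H]2C(C)(C)[C@@H](O[Si](C)(C)C(C)(C)C)CC[C@]12C | intermediate
9 | 6β-acetoxy-3β-(tert-butyldimethylsilyloxy)-11-nor-5α-drim-7-en-9-one | O=C1C(C)=C[C@@H](OC(C)=O)[C@H]2C(C)(C)[C@@H](O[Si](C)(C)C(C)(C)C)CC[C@]12C | intermediate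
10 | 3β-(tert-butyldimethylsilyloxy)-11-nor-5α-drim-6-en-9-one (C8 epimers) | O=C1C(C)C=C[C@H]2C(C)(C)[C@@H](O[Si](C)(C)C(C)(C)C)CC[C@]12C | intermediate (not isolated)
11 | 3β-(tert-butyldimethylsilyloxy)-11-nor-5α-drim-7-en-9-one | O=C1C(C)=CC[C@H]2C(C)(C)[C@@H](O[Si](C)(C)C(C)(C)C)CC[C@]12C | intermediate
12 | 3β-(tert-butyldimethylsilyloxy)-7α,8α-epoxy-11-nor-5α-driman-9-one | O=C1[C@]2(C)O[C@@H]2C[C@H]3C(C)(C)[C@@H](O[Si](C)(C)C(C)(C)C)CC[C@]13C | intermediate
13 | hydrazone of 12 at C9 | NN=C1[C@]2(C)O[C@@H]2C[C@H]3C(C)(C)[C@@H](O[Si](C)(C)C(C)(C)C)CC[C@]13C | intermediate (not isolated)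
14 | 3β-(tert-butyldimethylsilyloxy)-11-nor-5α-drim-8-en-7α-ol | C1=C(C)[C@H](O)C[C@H]2C(C)(C)[C@@H](O[Si](C)(C)C(C)(C)C)CC[C@]12C | intermediate
15 | 3β-(tert-butyldimethylsilyloxy)-7α-[(tributylstannyl)methoxy]-11-nor-5α-drim-8-ene | C1=C(C)[C@H](OC[Sn](CCCC)(CCCC)CCCC)C[C@H]2C(C)(C)[C@@H](O[Si](C)(C)C(C)(C)C)CC[C@]12C | intermediate
16 | 3β-(tert-butyldimethylsilyloxy)-7α-(lithiomethoxy)-11-nor-5α-drim-8-ene | C1=C(C)[C@H](OC[Li])C[C@H]2C(C)(C)[C@@H](O[Si](C)(C)C(C)(C)C)CC[C@]12C | intermediate (not isolated)
17 | 3β-(tert-butyldimethylsilyloxy)-9βH-drim-7-en-11-ol (9α-CH2OH) | OC[C@@H]1C(C)=CC[C@H]2C(C)(C)[C@@H](O[Si](C)(C)C(C)(C)C)CC[C@]12C | intermediate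
18 | isofraxidin (7-hydroxy-6,8-dimethoxycoumarin) | COc1cc2ccc(=O)oc2c(OC)c1O | starting material
19 | 7-{[3β-(tert-butyldimethylsilyloxy)-9βH-drim-7-en-11-yl]oxy}-6,8-dimethoxycoumarin | COc1cc2ccc(=O)oc2c(OC)c1OC[C@@H]1C(C)=CC[C@H]2C(C)(C)[C@@H](O[Si](C)(C)C(C)(C)C)CC[C@]12C | intermediate
20 | 7-[(3β-hydroxy-9βH-drim-7-en-11-yl)oxy]-6,8-dimethoxycoumarin | COc1cc2ccc(=O)oc2c(OC)c1OC[C@@H]1C(C)=CC[C@H]2C(C)(C)[C@@H](O)CC[C@]12C | intermediate
21 | 7-[(3β-acetoxy-9βH-drim-7-en-11-yl)oxy]-6,8-dimethoxycoumarin (CNP0285931.2) | COc1cc2ccc(=O)oc2c(OC)c1OC[C@@H]1C(C)=CC[C@H]2C(C)(C)[C@@H](OC(C)=O)CC[C@]12C | target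

## Step count and least certain steps

Total step count: 14 steps. Longest linear sequence: 14 steps (1 to 21); 3 and 18 are purchased and enter at steps 2 and 12.

Step 2 (key step). The most likely failures are a low rate and poor facial selectivity. The inside methyl group of 2 disfavours the reactive s-cis conformer. The catalyst can bind either carbonyl of 3: binding at the more basic, unhindered carbonyl (the future C6) makes the methyl-bearing carbon the electrophilic end, which opposes the sterically dictated orientation. The reaction may then pass through a poorly organized transition state with erosion of enantioselectivity, or protodesilylation of 2 may outrun cycloaddition. The fallback sets out from 2 and 3 and runs the cycloaddition without catalyst (toluene, 110 °C, sealed vessel, a trace of 2,6-di-tert-butyl-4-methylphenol). In the uncatalysed reaction the orientation is governed by the carbonyl flanked by the two methyl groups and so agrees with the steric preference. This would give 4 as a racemate with the enantiomeric cis adduct F1; the two are separated by preparative chromatography on a chiral stationary phase (amylose tris(3,5-dimethylphenylcarbamate)), and the route is rejoined at 4.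

Step 3. The most likely failure is incomplete or unfavourable equilibration at C5, because the cis-fused isomer can avoid the 1,3-diaxial contact between the 4β- and 10β-methyl groups that the trans isomer must carry. The fallback sets out from 4 and replaces thermodynamic by kinetic control. Deprotonation at C5 with LiN(SiMe3)2 in THF at −78 °C gives the lithium dienolate F2, which is quenched at −78 °C with AcOH; proton delivery to C5 anti to the adjacent C10 methyl group should give 5. Desilylation with aqueous HF in MeCN at 0 °C, too mild to re-equilibrate C5, then gives 6, where the route is rejoined and reduced at once in step 4.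

Step 6. The most likely failure is stalled acylation, since the 6β-hydroxyl sits between two syn-axial methyl groups, and under forcing conditions dehydration toward C5. The fallback sets out from 8 and removes the oxygen by a radical path. NaH, CS2 and MeI in THF at 0 °C give the S-methyl xanthate F3 (the alkoxide adds to the small CS2 molecule where an acylpyridinium ion cannot reach). Bu3SnH with azobisisobutyronitrile in toluene at 80 °C then removes the C6 oxygen through the allylic radical (Barton–McCombie deoxygenation); a [3,3] shift of the allylic xanthate would be harmless because both isomers give the same radical. Treatment with 1,8-diazabicyclo[5.4.0]undec-7-ene as in step 7 brings any 10 into conjugation, and the route is rejoined at 11.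

Step 9. The most likely failure is slow hydrazone formation at a ketone flanked by two fully substituted carbons, so that opening of the epoxide by hydrazine competes. The fallback sets out from 12. NaBH4 in MeOH at 0 °C reduces the ketone to the epoxy alcohol F4 (either C9 epimer serves), and NaH, CS2 and MeI give its xanthate F5. Bu3SnH with azobisisobutyronitrile in toluene at 80 °C generates the C9 radical, which opens the adjacent epoxide by scission of the C8–O bond; the C7 alkoxyl radical takes hydrogen from the stannane. This gives 14 with the 7α-oxygen untouched, where the route is rejoined.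

Step 12. The most likely failure is slow displacement at the alkoxyphosphonium stage, because the alcohol is β-branched and axial and the phenol carries two ortho substituents; alkylation of the reduced azodicarboxylate or elimination toward the exocyclic diene would then take over. The fallback sets out from 17. (CF3SO2)2O and 2,6-lutidine in CH2Cl2 at −78 °C give the primary triflate F6, which is added to the cesium salt of 18 (Cs2CO3, DMF, −20 → 0 °C). Direct SN2 displacement at C11 at low temperature should give 19, where the route is rejoined.

## Further compounds

F1 | step 2 | enantiomer of 4, (4aS,8aR)-configured cis adduct | O=C1C(C)=CC(=O)[C@H]2C(C)(C)C(O[Si](C(C)C)(C(C)C)C(C)C)=CC[C@@]12C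
F2 | step 3 | lithium C5–C6 dienolate of 4 | [Li]OC1=C2C(C)(C)C(O[Si](C(C)C)(C(C)C)C(C)C)=CC[C@]2(C)C(=O)C(C)=C1
F3 | step 6 | O-(6β) S-methyl xanthate of 8 | O=C1C(C)=C[C@@H](OC(=S)SC)[C@H]2C(C)(C)[C@@H](O[Si](C)(C)C(C)(C)C)CC[C@]12C
F4 | step 9 | 3β-(tert-butyldimethylsilyloxy)-7α,8α-epoxy-11-nor-5α-driman-9-ol (C9 epimers) | OC1[C@]2(C)O[C@@H]2C[C@H]3C(C)(C)[C@@H](O[Si](C)(C)C(C)(C)C)CC[C@]13C
F5 | step 9 | O-(C9) S-methyl xanthate of F4 | CSC(=S)OC1[C@]2(C)O[C@@H]2C[C@H]3C(C)(C)[C@@H](O[Si](C)(C)C(C)(C)C)CC[C@]13C
F6 | step 12 | C11 trifluoromethanesulfonate of 17 | O=S(=O)(OC[C@@H]1C(C)=CC[C@H]2C(C)(C)[C@@H](O[Si](C)(C)C(C)(C)C)CC[C@]12C)C(F)(F)F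
A1 | alternative 1 | 7-{[(2Z,6E,10S)-10,11-epoxy-3,7,11-trimethyldodeca-2,6-dienyl]oxy}-6,8-dimethoxycoumarin | COc1cc2ccc(=O)oc2c(OC)c1OC/C=C(C)\CC/C=C(\C)CC[C@@H]1OC1(C)C
A2 | alternative 1 | 3-deacetyl target (3β-alcohol, same structure as 20) | COc1cc2ccc(=O)oc2c(OC)c1OC[C@@H]1C(C)=CC[C@H]2C(C)(C)[C@@H](O)CC[C@]12C
A3 | alternative 2 | (2Z)-3-methylpenta-2,4-dienyl (2E)-4-[(4R)-4-benzyl-2-oxooxazolidin-3-yl]-2-methyl-4-oxobut-2-enoate | C=C/C(C)=C\COC(=O)/C(C)=C/C(=O)N1[C@H](Cc2ccccc2)COC1=O
A4 | alternative 2 | ring B lactone imide (C5, C9, C10 set; C7=C8 in place) | O=C1OC[C@@H]2C(C)=CC[C@@H](C(=O)N3[C@H](Cc4ccccc4)COC3=O)[C@]12C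
A5 | alternative 3 | 4-[(E)-3,3-diethoxyprop-1-enyl]-2,4-dimethoxy-3-{[3β-(tert-butyldimethylsilyloxy)-9βH-drim-7-en-11-yl]oxy}cyclobut-2-en-1-one (C4 epimers) | O=C1C(OC)=C(OC[C@@H]2C(C)=CC[C@H]3C(C)(C)[C@@H](O[Si](C)(C)C(C)(C)C)CC[C@]23C)C1(OC)/C=C/C(OCC)OCC
A6 | alternative 3 | 2-hydroxy-3,5-dimethoxy-4-{[3β-(tert-butyldimethylsilyloxy)-9βH-drim-7-en-11-yl]oxy}benzaldehyde diethyl acetal | Oc1c(OC)c(OC[C@@H]2C(C)=CC[C@H]3C(C)(C)[C@@H](O[Si](C)(C)C(C)(C)C)CC[C@]23C)c(OC)cc1C(OCC)OCC
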